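(The rate constants belong to no real substance; what happens was integrated by code.)

**Charge and question.** Per mole of substrate, 0.900 mole of partner goes in, and each double product takes two partner, so the charge holds partner for 0.450 mole of double product.

in all of them: substrate 0.10 M; partner 0.900 equiv

| run | remark | time |
|---|---|---|
| alpha | one stirred flow tank at steady state, fed with the mixture as stated, mean residence time 250 min |  |
| delta | a single well-mixed tank run continuously and read at steady state, 25 min in it on average |  |
| gamma | plug flow through a tube for 25 min, no back-mixing | 25 min |
| eta | a closed flask charged with all of it at once and left for 25 min | 25 min |

1. the set-up with the highest amount of double product at the outlet or at the end, in percent of the substrate put in ("none" if the first two lie within 2 percentage points) (alpha / delta / gamma / eta / none)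
2. amount of double product at the outlet or at the end, in percent of the substrate put in, alpha
3. amount of double product at the outlet or at the end, in percent of the substrate put in, delta
4. amount of double product at the outlet or at the end, in percent of the substrate put in, gamma
5. amount of double product at the outlet or at the end, in percent of the substrate put in, eta

- two of one species on the left: rate k times its square, two consumed each time
- the stated concentrations are those of everything mixed, before any reaction; amounts are the same in each set-up
- run time (gamma): 25 min

**One ratio.** Partner stands on the left of the step from substrate and of the step from single product, so its concentration multiplies both rates and cancels when one is divided by the other. What remains is the selectivity factor s, the rate constant of the step from single product over that of the step from substrate: 1.10. With x the fraction of substrate left, a closed flask or tube holds a fraction (x^s − x)/(1 − s) as single product, and a stirred tank holds (1 − x)/(1 + s(1 − x)/x). Double product is the substrate charged less these two fractions, substrate left and single product.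

**Flask against tank.** The closed flask eta and the tank delta look nearly the same, with one charge and 25 min. With half of the substrate left, this reckoning gives 16.6 % of double product in a flask and 26.2 % in a tank, so the tank makes more per substrate spent. But the tank works at its outlet concentrations, so the substrate left need not match in the two. That depends on partner, which self-condensation also consumes: at the start of eta, the step from substrate uses partner at 0.75 of the rate of self-condensation. The reckoning therefore commits to no yield; it turns substrate left into double product once that is read.

**The forecast.** It named alpha best, with 22.2 % for alpha, 6.8 % for delta, 6.4 % for gamma and 6.4 % for eta: “The ten-fold longer residence time in alpha dominates everything”.

**The result.** The simulation puts alpha highest, with 22.2 % for alpha, 6.82 % for delta, 6.34 % for gamma and 6.34 % for eta.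

    partner + single product → double product (k1 = 0.0064 L mol⁻¹ s⁻¹)
    substrate + partner → single product (k2 = 0.0058 L mol⁻¹ s⁻¹)
    2 partner → self-condensation product (k3 = 0.0043 L mol⁻¹ s⁻¹)

**Partner falling.** The flask eta ends with 67.9 % of its substrate left, and s turns that into 6.34 % of double product. The tank delta, with 74.8 % left, gives 6.82 %. In eta, partner stands at 24 % of its charge by the end, and the run with partner held at its charge reaches 19.9 %, so the depletion of partner takes 14 percentage points from that flask.

**Second flask.** The neighbour of eta charged with 0.360 equiv of partner leaves 83.4 % of its substrate, which s turns into 1.61 % of double product. The simulation gives 1.61 %.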